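The 1-aryltetralin is cut at C1–C8a. C1 is the benzylic carbon of ring B, para to that ring's phenolic oxygen, and in the open-chain (2R,3R)-dibenzylbutane it lies within six-ring reach of C8a of ring C, the unhindered carbon para to the C6 methoxy group. Anodic oxidation of the free ring B phenol of the precursor, whose ring C is masked as a benzyl ether, should turn C1 into a quinone methide carbon that ring C captures, closing the carbocycle and setting C1 trans to the C2 methyl group in one operation. The precursor comes from an auxiliary-derived trans-dibenzylbutyrolactone bearing orthogonal allyl and benzyl ethers; the erythro side chain is then grown from ethyl (S)-lactate.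

Key step: step 11

Remark: the tetralin is numbered C1–C8a (aryl on C1, methyls on C2 and C3, OMe on C6, OH on C7); ring A is the guaiacyl ring of the side chain, ring B the aryl group on C1, ring C the arene of the tetralin, Cα and Cβ are the carbinol and ether carbons of the side chain; crude intermediates that are carried on without purification are treated as not isolated.

Step 1
Reactants: 1 3-(4-hydroxy-3-methoxyphenyl)propanoic acid
Product: 2 3-[3-methoxy-4-(prop-2-en-1-yloxy)phenyl]propanoic acid
Conditions: allyl bromide, KOH, EtOH–H2O, reflux; then HCl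
Reagents that add atoms: allyl bromide, C=CCBr
Why: Williamson etherification of the phenoxide in aqueous alkali, where the carboxylate is a much poorer nucleophile and any allyl ester formed is saponified in the same pot, should leave only the aryl allyl ether after acidification; no stereocentre is involved.

Step 2
Reactants: 2 3-[3-methoxy-4-(prop-2-en-1-yloxy)phenyl]propanoic acid; 3 (4S)-4-benzyl-1,3-oxazolidin-2-one
Product: 5 (4S)-4-benzyl-3-{3-[3-methoxy-4-(prop-2-en-1-yloxy)phenyl]propanoyl}-1,3-oxazolidin-2-one, via mixed pivalic anhydride 4 (not isolated)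
Conditions: pivaloyl chloride, Et3N, THF, −20 °C; then 3, LiCl, −20 °C → rt
Reagents that add atoms: none
Why: N-Acylation of the oxazolidinone through the mixed pivalic anhydride, which LiCl-activated 3 attacks at the less hindered acyl carbon, is the standard one-pot way to load an Evans auxiliary and creates no stereocentre.

Step 3
Reactants: 5 (4S)-4-benzyl-3-{3-[3-methoxy-4-(prop-2-en-1-yloxy)phenyl]propanoyl}-1,3-oxazolidin-2-one
Product: 7 tert-butyl (3R)-4-[(4S)-4-benzyl-2-oxo-1,3-oxazolidin-3-yl]-3-{[3-methoxy-4-(prop-2-en-1-yloxy)phenyl]methyl}-4-oxobutanoate, via sodium Z-enolate 6 (not isolated)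
Conditions: NaN(SiMe3)2, THF, −78 °C; tert-butyl bromoacetate, −78 → −40 °C
Reagents that add atoms: tert-butyl bromoacetate, CC(C)(C)OC(=O)CBr
Why: Evans asymmetric alkylation, in which the chelated sodium Z-enolate 6 is attacked by the bromoacetate on the face opposite the C4 benzyl group of the auxiliary, should set the new α-carbon as R.

Step 4
Reactants: 7 tert-butyl (3R)-4-[(4S)-4-benzyl-2-oxo-1,3-oxazolidin-3-yl]-3-{[3-methoxy-4-(prop-2-en-1-yloxy)phenyl]methyl}-4-oxobutanoate
Product: 9 (4R)-4-{[3-methoxy-4-(prop-2-en-1-yloxy)phenyl]methyl}oxolan-2-one, via hydroxy tert-butyl ester 8 (not isolated)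
Conditions: LiBH4, MeOH (1 equiv), THF, 0 °C; aq NH4Cl work-up; then TsOH·H2O (cat.), toluene, 80 °C
Reagents that add atoms: none
Why: LiBH4 reduces the activated exocyclic imide carbonyl but not the tert-butyl ester (chemoselective reductive removal of the auxiliary), and acid-catalysed lactonisation of the resulting γ-hydroxy ester then closes the five-membered lactone with the stereocentre untouched.

Step 5
Reactants: 10 (4-benzyloxy-3-methoxyphenyl)methanol
Product: 11 1-(benzyloxy)-4-(bromomethyl)-2-methoxybenzene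
Conditions: PBr3, Et2O, 0 °C
Reagents that add atoms: phosphorus tribromide, BrP(Br)Br
Why: Bromination of an electron-rich benzylic alcohol with PBr3 (SN2 displacement of the intermediate phosphite ester) is routine for this known bromide, which is used at once because it is labile.

Step 6
Reactants: 9 (4R)-4-{[3-methoxy-4-(prop-2-en-1-yloxy)phenyl]methyl}oxolan-2-one; 11 1-(benzyloxy)-4-(bromomethyl)-2-methoxybenzene
Product: 13 (3R,4R)-3-[(4-benzyloxy-3-methoxyphenyl)methyl]-4-{[3-methoxy-4-(prop-2-en-1-yloxy)phenyl]methyl}oxolan-2-one, via lithium enolate 12 (not isolated)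
Conditions: LiN(SiMe3)2, THF, −78 °C; then 11, −78 → −30 °C
Reagents that add atoms: none
Why: Enolate alkylation of a β-substituted γ-butyrolactone, in which the benzylic bromide approaches the lithium enolate 12 anti to the C4 arylmethyl group, should set C3 as R and give the trans-3,4-disubstituted lactone.

Step 7
Reactants: 13 (3R,4R)-3-[(4-benzyloxy-3-methoxyphenyl)methyl]-4-{[3-methoxy-4-(prop-2-en-1-yloxy)phenyl]methyl}oxolan-2-one
Product: 14 (2R,3R)-2-[(4-benzyloxy-3-methoxyphenyl)methyl]-3-{[3-methoxy-4-(prop-2-en-1-yloxy)phenyl]methyl}butane-1,4-diol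
Conditions: LiAlH4, THF, 0 °C → rt
Reagents that add atoms: none
Why: LiAlH4 reduction of the lactone to the 1,4-diol touches neither stereocentre nor the allyl and benzyl aryl ethers.

Step 8
Reactants: 14 (2R,3R)-2-[(4-benzyloxy-3-methoxyphenyl)methyl]-3-{[3-methoxy-4-(prop-2-en-1-yloxy)phenyl]methyl}butane-1,4-diol
Product: 15 (2R,3R)-2-[(4-benzyloxy-3-methoxyphenyl)methyl]-3-{[3-methoxy-4-(prop-2-en-1-yloxy)phenyl]methyl}butane-1,4-diyl dimethanesulfonate
Conditions: MsCl (excess), Et3N, CH2Cl2, 0 °C
Reagents that add atoms: methanesulfonyl chloride, CS(=O)(=O)Cl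
Why: Sulfonylation of both primary alcohols with excess MsCl and Et3N at 0 °C is fast enough to outrun cyclisation of the monomesylate to a tetrahydrofuran and leaves the stereocentres alone.

Step 9
Reactants: 15 (2R,3R)-2-[(4-benzyloxy-3-methoxyphenyl)methyl]-3-{[3-methoxy-4-(prop-2-en-1-yloxy)phenyl]methyl}butane-1,4-diyl dimethanesulfonate
Product: 16 1-(benzyloxy)-4-{(2R,3R)-4-[3-methoxy-4-(prop-2-en-1-yloxy)phenyl]-2,3-dimethylbutyl}-2-methoxybenzene
Conditions: LiEt3BH, THF, 0 °C → rt
Reagents that add atoms: none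
Why: SN2 hydride displacement of the two primary mesylates by LiEt3BH, the most nucleophilic common hydride for C–O cleavage of sulfonates, should turn both CH2OMs groups into methyl groups without touching the neighbouring stereocentres.

Step 10
Reactants: 16 1-(benzyloxy)-4-{(2R,3R)-4-[3-methoxy-4-(prop-2-en-1-yloxy)phenyl]-2,3-dimethylbutyl}-2-methoxybenzene
Product: 17 4-[(2R,3R)-4-(4-benzyloxy-3-methoxyphenyl)-2,3-dimethylbutyl]-2-methoxyphenol
Conditions: Pd(PPh3)4 (cat.), morpholine, THF, rt
Reagents that add atoms: none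
Why: Tsuji–Trost-type deallylation, in which zerovalent palladium ionises the aryl allyl ether to a π-allyl complex that morpholine captures, frees the ring B phenol while the benzyl ether, which cannot ionise in this way, stays.

Step 11
Reactants: 17 4-[(2R,3R)-4-(4-benzyloxy-3-methoxyphenyl)-2,3-dimethylbutyl]-2-methoxyphenol
Product: 19 4-[(1S,2S,3R)-7-benzyloxy-6-methoxy-2,3-dimethyl-1,2,3,4-tetrahydronaphthalen-1-yl]-2-methoxyphenol, via para-quinone methide 18 (not isolated)
Conditions: graphite anode, Pt cathode, undivided cell, constant current (about 5 mA cm−2, about 2 F mol−1), nBu4NBF4 (0.1 M), (CF3)2CHOH (HFIP)–CH2Cl2 4:1, 5 mM in 17, 0 °C, N2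
Reagents that add atoms: none
Why: Ring B, the only free phenol and the most easily oxidised part of 17, gives up two electrons and two protons at the carbon anode to form para-quinone methide 18, whose exocyclic carbon (the future C1) is attacked by C8a of ring C in an intramolecular Friedel–Crafts (vinylogous Michael) alkylation, and proton loss rearomatises both rings while the cathode releases H2. The closest known reaction types are the anodic two-electron oxidation of para-alkylphenols to quinone methides that are captured by nucleophiles, and the DDQ-mediated quinone-methide cyclisation of dibenzylbutane lignans to 1-aryltetralins. The new carbocycle closes in a 6-exo-trig mode onto the exocyclic methide carbon. C1 should be set as S by the existing C2 and C3 centres through a chair-like transition state in which the aryl group and both methyl groups are pseudo-equatorial, which leads to the 1,2-trans, 2,3-trans ring. Chemoselectivity rests on the free phenol being oxidised well below the benzyl-protected dialkoxyarene ring C, regioselectivity on C8a being para to the C6 methoxy group and unhindered whereas the other ortho carbon is flanked by that methoxy group, and the non-nucleophilic, cation-stabilising HFIP should keep solvent from capturing 18. The charge is limited and the solution kept dilute to hold back further oxidation of the product phenol and intermolecular phenol coupling.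

Step 12
Reactants: 19 4-[(1S,2S,3R)-7-benzyloxy-6-methoxy-2,3-dimethyl-1,2,3,4-tetrahydronaphthalen-1-yl]-2-methoxyphenol; 20 ethyl (2S)-2-hydroxypropanoate
Product: 21 ethyl (2R)-2-{4-[(1S,2S,3R)-7-benzyloxy-6-methoxy-2,3-dimethyl-1,2,3,4-tetrahydronaphthalen-1-yl]-2-methoxyphenoxy}propanoate
Conditions: PPh3, DIAD, THF, 0 °C → rt
Reagents that add atoms: none
Why: Mitsunobu etherification, in which the phenoxide displaces the activated oxyphosphonium group of the α-hydroxy ester by SN2, should invert the (S)-lactate carbon to the (R)-aryloxy centre that becomes Cβ.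

Step 13
Reactants: 21 ethyl (2R)-2-{4-[(1S,2S,3R)-7-benzyloxy-6-methoxy-2,3-dimethyl-1,2,3,4-tetrahydronaphthalen-1-yl]-2-methoxyphenoxy}propanoate
Product: 22 (2R)-2-{4-[(1S,2S,3R)-7-benzyloxy-6-methoxy-2,3-dimethyl-1,2,3,4-tetrahydronaphthalen-1-yl]-2-methoxyphenoxy}-N-methoxy-N-methylpropanamide
Conditions: MeNH(OMe)·HCl, iPrMgCl, THF, −20 → −10 °C
Reagents that add atoms: N,O-dimethylhydroxylamine hydrochloride, CNOC.Cl
Why: Weinreb amide formation by aminolysis of the ester with the chloromagnesium amide of N,O-dimethylhydroxylamine should proceed at low temperature without enolising the α-aryloxy centre, since no free Grignard reagent remains and the magnesium amide is only weakly basic.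

Step 14
Reactants: 23 4-bromo-2-methoxyphenol
Product: 24 1-(benzyloxy)-4-bromo-2-methoxybenzene
Conditions: BnBr, K2CO3, acetone, reflux
Reagents that add atoms: benzyl bromide, BrCc1ccccc1
Why: Williamson benzylation of the phenol under mild carbonate conditions protects ring A with the same group as ring C, so that one hydrogenolysis can free both at the end.

Step 15
Reactants: 22 (2R)-2-{4-[(1S,2S,3R)-7-benzyloxy-6-methoxy-2,3-dimethyl-1,2,3,4-tetrahydronaphthalen-1-yl]-2-methoxyphenoxy}-N-methoxy-N-methylpropanamide; 24 1-(benzyloxy)-4-bromo-2-methoxybenzene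
Product: 26 (2R)-1-(4-benzyloxy-3-methoxyphenyl)-2-{4-[(1S,2S,3R)-7-benzyloxy-6-methoxy-2,3-dimethyl-1,2,3,4-tetrahydronaphthalen-1-yl]-2-methoxyphenoxy}propan-1-one, via arylmagnesium bromide 25 (not isolated)
Conditions: 24, Mg, THF, reflux; then 22, THF, 0 °C; aq NH4Cl
Reagents that add atoms: none
Why: Weinreb ketone synthesis, in which the aryl Grignard reagent 25 adds once to give a magnesium-chelated tetrahedral intermediate that collapses to the ketone only on work-up, prevents over-addition and keeps the Cβ centre out of reach of base.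

Step 16
Reactants: 26 (2R)-1-(4-benzyloxy-3-methoxyphenyl)-2-{4-[(1S,2S,3R)-7-benzyloxy-6-methoxy-2,3-dimethyl-1,2,3,4-tetrahydronaphthalen-1-yl]-2-methoxyphenoxy}propan-1-one
Product: 27 (1S,2R)-1-(4-benzyloxy-3-methoxyphenyl)-2-{4-[(1S,2S,3R)-7-benzyloxy-6-methoxy-2,3-dimethyl-1,2,3,4-tetrahydronaphthalen-1-yl]-2-methoxyphenoxy}propan-1-ol
Conditions: Zn(BH4)2, Et2O–CH2Cl2, −30 → 0 °C; aq NH4Cl
Reagents that add atoms: none
Why: Chelation-controlled reduction (Cram cyclic model), in which zinc bridges the carbonyl and aryloxy oxygens and hydride arrives from the face flanked by the Cβ hydrogen and not by its methyl group, should set Cα as S and so give the erythro (1S,2R) alcohol.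

Step 17
Reactants: 27 (1S,2R)-1-(4-benzyloxy-3-methoxyphenyl)-2-{4-[(1S,2S,3R)-7-benzyloxy-6-methoxy-2,3-dimethyl-1,2,3,4-tetrahydronaphthalen-1-yl]-2-methoxyphenoxy}propan-1-ol
Product: 28 4-[(1S,2R)-1-hydroxy-2-{4-[(1S,2S,3R)-7-hydroxy-6-methoxy-2,3-dimethyl-1,2,3,4-tetrahydronaphthalen-1-yl]-2-methoxyphenoxy}propyl]-2-methoxyphenol
Conditions: H2 (1 atm), Pd/C, EtOAc–EtOH, rt
Reagents that add atoms: none
Why: Catalytic hydrogenolysis of the two benzyl aryl ethers over Pd/C under neutral conditions is much faster than C–O cleavage of the secondary benzylic alcohol or of the alkyl aryl ether, so it should unmask both phenols and leave all five stereocentres as set.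

Compound list
1 | 3-(4-hydroxy-3-methoxyphenyl)propanoic acid | COc1cc(CCC(=O)O)ccc1O | starting material
2 | 3-[3-methoxy-4-(prop-2-en-1-yloxy)phenyl]propanoic acid | C=CCOc1ccc(CCC(=O)O)cc1OC | intermediate
3 | (4S)-4-benzyl-1,3-oxazolidin-2-one | O=C1N[C@@H](Cc2ccccc2)CO1 | starting material
4 | 3-[3-methoxy-4-(prop-2-en-1-yloxy)phenyl]propanoic 2,2-dimethylpropanoic anhydride | C=CCOc1ccc(CCC(=O)OC(=O)C(C)(C)C)cc1OC | intermediate
5 | (4S)-4-benzyl-3-{3-[3-methoxy-4-(prop-2-en-1-yloxy)phenyl]propanoyl}-1,3-oxazolidin-2-one | C=CCOc1ccc(CCC(=O)N2[C@@H](Cc3ccccc3)COC2=O)cc1OC | intermediate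
6 | sodium (1Z)-1-[(4S)-4-benzyl-2-oxo-1,3-oxazolidin-3-yl]-3-[3-methoxy-4-(prop-2-en-1-yloxy)phenyl]prop-1-en-1-olate | [Na+].[O-]/C(=C\Cc1ccc(OCC=C)c(OC)c1)N1[C@@H](Cc2ccccc2)COC1=O | intermediate
7 | tert-butyl (3R)-4-[(4S)-4-benzyl-2-oxo-1,3-oxazolidin-3-yl]-3-{[3-methoxy-4-(prop-2-en-1-yloxy)phenyl]methyl}-4-oxobutanoate | C=CCOc1ccc(C[C@H](CC(=O)OC(C)(C)C)C(=O)N2[C@@H](Cc3ccccc3)COC2=O)cc1OC | intermediate
8 | tert-butyl (3R)-3-(hydroxymethyl)-4-[3-methoxy-4-(prop-2-en-1-yloxy)phenyl]butanoate | C=CCOc1ccc(C[C@H](CC(=O)OC(C)(C)C)CO)cc1OC | intermediate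
9 | (4R)-4-{[3-methoxy-4-(prop-2-en-1-yloxy)phenyl]methyl}oxolan-2-one | O=C1C[C@@H](Cc2ccc(OCC=C)c(OC)c2)CO1 | intermediate
10 | (4-benzyloxy-3-methoxyphenyl)methanol | COc1cc(CO)ccc1OCc1ccccc1 | starting material
11 | 1-(benzyloxy)-4-(bromomethyl)-2-methoxybenzene | COc1cc(CBr)ccc1OCc1ccccc1 | intermediate
12 | lithium (4R)-4-{[3-methoxy-4-(prop-2-en-1-yloxy)phenyl]methyl}-4,5-dihydrofuran-2-olate | [Li+].[O-]C1=C[C@@H](Cc2ccc(OCC=C)c(OC)c2)CO1 | intermediate
13 | (3R,4R)-3-[(4-benzyloxy-3-methoxyphenyl)methyl]-4-{[3-methoxy-4-(prop-2-en-1-yloxy)phenyl]methyl}oxolan-2-one | O=C1OC[C@H](Cc2ccc(OCC=C)c(OC)c2)[C@H]1Cc1ccc(OCc2ccccc2)c(OC)c1 | intermediate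
14 | (2R,3R)-2-[(4-benzyloxy-3-methoxyphenyl)methyl]-3-{[3-methoxy-4-(prop-2-en-1-yloxy)phenyl]methyl}butane-1,4-diol | OC[C@H](Cc1ccc(OCC=C)c(OC)c1)[C@H](CO)Cc1ccc(OCc2ccccc2)c(OC)c1 | intermediate
15 | (2R,3R)-2-[(4-benzyloxy-3-methoxyphenyl)methyl]-3-{[3-methoxy-4-(prop-2-en-1-yloxy)phenyl]methyl}butane-1,4-diyl dimethanesulfonate | CS(=O)(=O)OC[C@H](Cc1ccc(OCC=C)c(OC)c1)[C@H](COS(C)(=O)=O)Cc1ccc(OCc2ccccc2)c(OC)c1 | intermediate
16 | 1-(benzyloxy)-4-{(2R,3R)-4-[3-methoxy-4-(prop-2-en-1-yloxy)phenyl]-2,3-dimethylbutyl}-2-methoxybenzene | C[C@H](Cc1ccc(OCC=C)c(OC)c1)[C@H](C)Cc1ccc(OCc2ccccc2)c(OC)c1 | intermediate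
17 | 4-[(2R,3R)-4-(4-benzyloxy-3-methoxyphenyl)-2,3-dimethylbutyl]-2-methoxyphenol | COc1cc(C[C@@H](C)[C@H](C)Cc2ccc(OCc3ccccc3)c(OC)c2)ccc1O | intermediate
18 | 4-[(2S,3R)-4-(4-benzyloxy-3-methoxyphenyl)-2,3-dimethylbutylidene]-2-methoxycyclohexa-2,5-dien-1-one (alkene geometry not defined) | COC1=CC(=C[C@@H](C)[C@H](C)Cc2ccc(OCc3ccccc3)c(OC)c2)C=CC1=O | intermediate
19 | 4-[(1S,2S,3R)-7-benzyloxy-6-methoxy-2,3-dimethyl-1,2,3,4-tetrahydronaphthalen-1-yl]-2-methoxyphenol | COc1cc(ccc1O)[C@H]1c2cc(OCc3ccccc3)c(OC)cc2C[C@@H](C)[C@@H]1C | intermediate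
20 | ethyl (2S)-2-hydroxypropanoate | CCOC(=O)[C@H](C)O | starting material
21 | ethyl (2R)-2-{4-[(1S,2S,3R)-7-benzyloxy-6-methoxy-2,3-dimethyl-1,2,3,4-tetrahydronaphthalen-1-yl]-2-methoxyphenoxy}propanoate | CCOC(=O)[C@@H](C)Oc1ccc(cc1OC)[C@H]1c2cc(OCc3ccccc3)c(OC)cc2C[C@@H](C)[C@@H]1C | intermediate
22 | (2R)-2-{4-[(1S,2S,3R)-7-benzyloxy-6-methoxy-2,3-dimethyl-1,2,3,4-tetrahydronaphthalen-1-yl]-2-methoxyphenoxy}-N-methoxy-N-methylpropanamide | CON(C)C(=O)[C@@H](C)Oc1ccc(cc1OC)[C@H]1c2cc(OCc3ccccc3)c(OC)cc2C[C@@H](C)[C@@H]1C | intermediate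
23 | 4-bromo-2-methoxyphenol | COc1cc(Br)ccc1O | starting material
24 | 1-(benzyloxy)-4-bromo-2-methoxybenzene | COc1cc(Br)ccc1OCc1ccccc1 | intermediate
25 | (4-benzyloxy-3-methoxyphenyl)magnesium bromide | COc1cc([Mg]Br)ccc1OCc1ccccc1 | intermediate
26 | (2R)-1-(4-benzyloxy-3-methoxyphenyl)-2-{4-[(1S,2S,3R)-7-benzyloxy-6-methoxy-2,3-dimethyl-1,2,3,4-tetrahydronaphthalen-1-yl]-2-methoxyphenoxy}propan-1-one | COc1cc(ccc1OCc1ccccc1)C(=O)[C@@H](C)Oc1ccc(cc1OC)[C@H]1c2cc(OCc3ccccc3)c(OC)cc2C[C@@H](C)[C@@H]1C | intermediate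
27 | (1S,2R)-1-(4-benzyloxy-3-methoxyphenyl)-2-{4-[(1S,2S,3R)-7-benzyloxy-6-methoxy-2,3-dimethyl-1,2,3,4-tetrahydronaphthalen-1-yl]-2-methoxyphenoxy}propan-1-ol | COc1cc(ccc1OCc1ccccc1)[C@H](O)[C@@H](C)Oc1ccc(cc1OC)[C@H]1c2cc(OCc3ccccc3)c(OC)cc2C[C@@H](C)[C@@H]1C | intermediate
28 | 4-[(1S,2R)-1-hydroxy-2-{4-[(1S,2S,3R)-7-hydroxy-6-methoxy-2,3-dimethyl-1,2,3,4-tetrahydronaphthalen-1-yl]-2-methoxyphenoxy}propyl]-2-methoxyphenol | COc1cc([C@H](O)[C@@H](C)Oc2ccc([C@H]3c4cc(O)c(OC)cc4C[C@@H](C)[C@@H]3C)cc2OC)ccc1O | target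

Total step count: 17
Longest linear sequence: 15 steps (steps 1–4, 6–13 and 15–17)

Steps most likely to fail

Step 11. The danger is further anodic oxidation of the product phenol at the now doubly benzylic C1, together with tautomerisation of the quinone methide to a styrene and intermolecular phenol coupling. The fallback separates oxidation from ring closure and uses chemical reagents of known behaviour. Setting out from 17, DDQ in CH2Cl2–MeOH at 0 °C should generate the same quinone methide and trap it with methanol as 4-[(1RS,2S,3R)-4-(4-benzyloxy-3-methoxyphenyl)-1-methoxy-2,3-dimethylbutyl]-2-methoxyphenol F1. BF3·OEt2 in CH2Cl2 at −40 °C should then ionise the benzylic ether of F1 and drive the same Friedel–Crafts closure under acid, with loss of methanol and the same chair-like control of C1, coming back to the route at 19.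

Step 16. The danger is poor facial selectivity: if the weakly basic aryloxy oxygen does not hold the zinc chelate, the open Felkin–Anh pathway leaks the threo epimer. The fallback replaces substrate control by catalyst control. Setting out from 26, a Corey–Bakshi–Shibata reduction with (S)-2-methyl-CBS-oxazaborolidine and BH3·SMe2 in THF at −20 °C, in which the aryl group is expected to act as the large substituent, should deliver hydride to the face that gives the (1S) carbinol whether or not a chelate forms. It comes back to the route at 27 and makes no compound outside the list (F0).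

Step 17. The danger is over-reduction: hydrogenolytic loss of the electron-rich benzylic hydroxyl group once the para phenol of ring A is unmasked. The fallback changes the order so that no benzylic alcohol is present during hydrogenolysis. Setting out from 26, H2 over Pd/C in EtOAc should remove both benzyl groups at the ketone stage to give (2R)-1-(4-hydroxy-3-methoxyphenyl)-2-{4-[(1S,2S,3R)-7-hydroxy-6-methoxy-2,3-dimethyl-1,2,3,4-tetrahydronaphthalen-1-yl]-2-methoxyphenoxy}propan-1-one F2. Chelation-controlled reduction of F2 with excess Zn(BH4)2 (to allow for the two phenols) should then lead directly to 28, where the fallback rejoins the route.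

Further compounds
F1 | step 11 | 4-[(1RS,2S,3R)-4-(4-benzyloxy-3-methoxyphenyl)-1-methoxy-2,3-dimethylbutyl]-2-methoxyphenol | COc1cc(C(OC)[C@@H](C)[C@H](C)Cc2ccc(OCc3ccccc3)c(OC)c2)ccc1O
F0 | step 16 | none | none
F2 | step 17 | (2R)-1-(4-hydroxy-3-methoxyphenyl)-2-{4-[(1S,2S,3R)-7-hydroxy-6-methoxy-2,3-dimethyl-1,2,3,4-tetrahydronaphthalen-1-yl]-2-methoxyphenoxy}propan-1-one | COc1cc(ccc1O)C(=O)[C@@H](C)Oc1ccc(cc1OC)[C@H]1c2cc(O)c(OC)cc2C[C@@H](C)[C@@H]1C
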